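**Remark (assumption on the chemistry):** the SMILES is read as the (2R,3R)-cis-2,3-dihydrobenzofuran carrying an erythro (7''R,8''S) guaiacylglycerol unit on the 4-oxygen of its C2 syringyl ring. O1/C2/C3 are dihydrofuran locants; C7''/C8''/C9'' are the glycerol carbons ArCH(OH), CH(OAr), CH2OH. TBS = tert-butyldimethylsilyl.

## Retrosynthetic overview

1. Feature: in the dihydrofuran ring the O1–C2 bond ends on the benzylic carbon C2, and the cis pair C2-aryl/C3-CH2OH is a syn aldol pair (C2–OH/C3-aryl) inverted at C2. O1–C2 is therefore cut as an invertive phenol etherification of syn diol monosilyl ether 22.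
2. 22 comes from an Evans boron syn-aldol (C2–C3 bond, both core stereocentres) between arylacetyl imide 14 and O-mesylsyringaldehyde 16. Imide 14 comes from eugenol by hydroboration, O-allylation, Claisen rearrangement and oxidative cleavage.
3. After ring closure the mesylate is removed, the C8''–O bond is made by Mitsunobu inversion of an (R)-glycerate, the C7''–aryl bond by Felkin–Anh addition of an aryllithium to the α-aryloxy aldehyde, and all silyl groups are removed at once.
4. Ring order: the three benzene rings are bought (eugenol, syringaldehyde, 4-bromoguaiacol); the dihydrofuran is the only ring formed (step 14).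

Key step: step 14

## Route

Step 1
Reactants: 1 eugenol
Product: 3 4-(3-hydroxypropyl)-2-methoxyphenol (dihydroconiferyl alcohol), via bis-boryl adduct 2 (not isolated)
Conditions: 9-BBN (2.3 equiv), THF, 0 °C→rt; then 3 M NaOH, 30% H2O2, 0 °C→rt
Reagents that add atoms: hydrogen peroxide, OO
Why: Hydroboration–oxidation with the bulky 9-BBN should place boron, then hydroxyl, on the terminal carbon of the allyl group (anti-Markovnikov), the phenol being only O-borylated with loss of H2 and set free again in the alkaline peroxide work-up.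

Step 2
Reactants: 3 4-(3-hydroxypropyl)-2-methoxyphenol
Product: 4 3-[4-(allyloxy)-3-methoxyphenyl]propan-1-ol
Conditions: allyl bromide (1.1 equiv), K2CO3, acetone, reflux
Reagents that add atoms: allyl bromide, C=CCBr
Why: Williamson etherification in which carbonate deprotonates only the phenol, so the primary alcohol should stay free.

Step 3
Reactants: 4 3-[4-(allyloxy)-3-methoxyphenyl]propan-1-ol
Product: 6 2-allyl-4-(3-hydroxypropyl)-6-methoxyphenol, via Claisen dienone 5 (not isolated)
Conditions: PhNEt2, 190 °C, argon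
Reagents that add atoms: none
Why: Aromatic Claisen rearrangement, a [3,3]-sigmatropic shift that can end only on the one unsubstituted ortho carbon (the other ortho position carries OMe and the para position the side chain), followed by tautomerisation of dienone 5 to the phenol.

Step 4
Reactants: 6 2-allyl-4-(3-hydroxypropyl)-6-methoxyphenol
Product: 7 3-[3-allyl-4-(benzyloxy)-5-methoxyphenyl]propan-1-ol
Conditions: BnBr (1.1 equiv), K2CO3, DMF, rt→50 °C
Reagents that add atoms: benzyl bromide, BrCc1ccccc1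
Why: Williamson benzylation of the phenoxide, again chemoselective over the primary alcohol under carbonate conditions, installs a phenol protecting group that is later removed by neutral hydrogenolysis.

Step 5
Reactants: 7 3-[3-allyl-4-(benzyloxy)-5-methoxyphenyl]propan-1-ol
Product: 8 tert-butyl{3-[3-allyl-4-(benzyloxy)-5-methoxyphenyl]propoxy}dimethylsilane
Conditions: TBSCl, imidazole, DMF, rt
Reagents that add atoms: tert-butyldimethylsilyl chloride, CC(C)(C)[Si](C)(C)Cl
Why: Standard imidazole-promoted silylation of the primary alcohol gives a silyl ether that should survive every step up to the final fluoride treatment.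

Step 6
Reactants: 8 tert-butyl{3-[3-allyl-4-(benzyloxy)-5-methoxyphenyl]propoxy}dimethylsilane
Product: 10 2-{2-(benzyloxy)-3-methoxy-5-[3-(TBS-oxy)propyl]phenyl}acetaldehyde, via vicinal diol 9 (not isolated)
Conditions: OsO4 (2 mol %), NaIO4 (4 equiv), 2,6-lutidine, dioxane–H2O 3:1, rt; crude product used at once
Reagents that add atoms: osmium tetroxide, O=[Os](=O)(=O)=O; sodium periodate, [Na+].[O-]I(=O)(=O)=O
Why: Lemieux–Johnson oxidative cleavage (catalytic osmylation to diol 9, periodate glycol cleavage) shortens the allyl group by one carbon without touching the arene, with lutidine suppressing over-oxidation.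

Step 7
Reactants: 10 2-{2-(benzyloxy)-3-methoxy-5-[3-(TBS-oxy)propyl]phenyl}acetaldehyde
Product: 11 2-{2-(benzyloxy)-3-methoxy-5-[3-(TBS-oxy)propyl]phenyl}acetic acid
Conditions: NaClO2, NaH2PO4, 2-methyl-2-butene, t-BuOH–H2O, 0 °C→rt
Reagents that add atoms: sodium chlorite, [Na+].[O-]Cl=O
Why: Pinnick oxidation converts the enolisable arylacetaldehyde to the acid under buffered conditions, the alkene scavenger removing HOCl before it can chlorinate the electron-rich ring.

Step 8
Reactants: 11 2-{2-(benzyloxy)-3-methoxy-5-[3-(TBS-oxy)propyl]phenyl}acetic acid; 12 (S)-4-benzyl-2-oxazolidinone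
Product: 14 (S)-4-benzyl-3-(2-{2-(benzyloxy)-3-methoxy-5-[3-(TBS-oxy)propyl]phenyl}acetyl)oxazolidin-2-one, via mixed pivalic anhydride 13 (not isolated)
Conditions: PivCl, Et3N, THF, −20 °C; then LiCl, 12, −20 °C→rt
Reagents that add atoms: none
Why: N-Acylation of the oxazolidinone through the mixed pivalic anhydride (LiCl/Et3N variant), in which the nucleophile attacks the less hindered arylacetyl carbonyl.

Step 9
Reactants: 15 syringaldehyde
Product: 16 4-formyl-2,6-dimethoxyphenyl methanesulfonate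
Conditions: MsCl, Et3N, CH2Cl2, 0 °C
Reagents that add atoms: methanesulfonyl chloride, CS(=O)(=O)Cl
Why: Sulfonylation of the phenol turns the para oxygen of the future C2 aryl group into an electron-poor substituent that is stable to hydride and hydrogenolysis.

Step 10
Reactants: 14 (S)-4-benzyl-3-(arylacetyl)oxazolidin-2-one; 16 4-formyl-2,6-dimethoxyphenyl methanesulfonate
Product: 19 (4S)-4-benzyl-3-[(2S,3S)-2-{2-(benzyloxy)-3-methoxy-5-[3-(TBS-oxy)propyl]phenyl}-3-hydroxy-3-(4-mesyloxy-3,5-dimethoxyphenyl)propanoyl]oxazolidin-2-one, via Z-boron enolate 17 (not isolated), via boron aldolate 18 (not isolated)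
Conditions: Bu2BOTf (1.2 equiv), i-Pr2NEt (1.4 equiv), CH2Cl2, −78→0 °C; then 16, −78→0 °C; pH 7 buffer, MeOH, 30% H2O2, 0 °C
Reagents that add atoms: none
Why: Evans boron syn-aldol reaction: the Z-dibutylboron enolate reacts through a closed Zimmerman–Traxler chair with the auxiliary carbonyl turned away (dipole minimised) and the benzyl group shielding one enolate face, which should give the (2S,3S) syn adduct and thus set both core stereocentres (the future C3 directly, the future C2 as its epimer).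

Step 11
Reactants: 19 syn aldol adduct
Product: 20 4-[(1S,2R)-2-{2-(benzyloxy)-3-methoxy-5-[3-(TBS-oxy)propyl]phenyl}-1,3-dihydroxypropyl]-2,6-dimethoxyphenyl methanesulfonate
Conditions: LiBH4 (2.5 equiv), THF, MeOH (1 equiv), 0 °C
Reagents that add atoms: none
Why: Reductive removal of the auxiliary with LiBH4, which attacks the exocyclic imide carbonyl and should leave the aryl mesylate, the ethers and both stereocentres untouched.

Step 12
Reactants: 20 (1S,2R)-1,3-diol
Product: 21 4-[(1S,2R)-2-{2-(benzyloxy)-3-methoxy-5-[3-(TBS-oxy)propyl]phenyl}-1-hydroxy-3-(TBS-oxy)propyl]-2,6-dimethoxyphenyl methanesulfonate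
Conditions: TBSCl (1.05 equiv), imidazole, CH2Cl2, −20→0 °C
Reagents that add atoms: tert-butyldimethylsilyl chloride, CC(C)(C)[Si](C)(C)Cl
Why: Kinetically selective silylation of the primary hydroxyl over the hindered secondary benzylic one leaves the C2 carbinol as the only free alcohol.

Step 13
Reactants: 21 benzyl-protected syn diol monosilyl ether
Product: 22 4-[(1S,2R)-1-hydroxy-2-{2-hydroxy-3-methoxy-5-[3-(TBS-oxy)propyl]phenyl}-3-(TBS-oxy)propyl]-2,6-dimethoxyphenyl methanesulfonate
Conditions: H2 (1 atm), 10% Pd/C, EtOAc, rt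
Reagents that add atoms: none
Why: Catalytic hydrogenolysis of the aryl benzyl ether under neutral conditions should free the ring-C phenol while the aryl mesylate, the silyl ethers and the electron-poor benzylic carbinol remain.

Step 14
Reactants: 22 syn phenol diol monosilyl ether
Product: 24 4-{(2R,3R)-7-methoxy-3-(TBS-oxymethyl)-5-[3-(TBS-oxy)propyl]-2,3-dihydrobenzofuran-2-yl}-2,6-dimethoxyphenyl methanesulfonate (cis), via alkoxyphosphonium phenoxide 23 (not isolated)
Conditions: PPh3 (1.5 equiv), DIAD (1.5 equiv), toluene, 0 °C→rt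
Reagents that add atoms: none
Why: Intramolecular Mitsunobu cyclodehydration, the known route from 2-(2-hydroxyaryl)ethanols to 2,3-dihydrobenzofurans: the PPh3–DIAD betaine is protonated by the ring-C phenol (the only acidic OH), the sole free alcohol, the C2 carbinol, becomes alkoxyphosphonium 23, and the phenoxide displaces triphenylphosphine oxide from the rear. The dihydrofuran ring closes in a 5-exo-tet mode (O1 attacks C2, leaving group outside the forming ring). C2 is the only centre touched: it is set by stereospecific SN2 inversion of the aldol-derived (S)-carbinol to (2R), while C3 keeps its aldol configuration, so the syn aldol pair should become the cis C2-aryl/C3-CH2OTBS pair. The step needs SN2 substitution to outrun ionisation at C2 (which would drain to the trans ring) and E2 loss to the stilbene; the para-mesyloxy group flanked by two meta-methoxy groups removes the oxygen lone-pair donation that would stabilise a benzylic cation, the nucleophile is held in a five-membered arrangement, and toluene at 0 °C disfavours ion pairs. Chemoselectivity is secured because the primary hydroxyl is silylated, so closure onto the CH2O carbon cannot compete.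

Step 15
Reactants: 24 cis-dihydrobenzofuran aryl mesylate
Product: 25 4-{(2R,3R)-7-methoxy-3-(TBS-oxymethyl)-5-[3-(TBS-oxy)propyl]-2,3-dihydrobenzofuran-2-yl}-2,6-dimethoxyphenol
Conditions: LDA (3 equiv), THF, −78→0 °C; aq. NH4Cl
Reagents that add atoms: none
Why: Base-induced aryl mesylate cleavage, in which LDA deprotonates the S-methyl group and the anion expels the aryloxide with loss of sulfene, avoids hydrolysis at the hindered sulfonyl centre, and at low temperature the lithium phenoxide should not reopen the cis ring through a p-quinone methide.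

Step 16
Reactants: 26 methyl (R)-2,2-dimethyl-1,3-dioxolane-4-carboxylate
Product: 27 methyl (R)-2,3-dihydroxypropanoate
Conditions: Dowex 50W-X8 (H+), MeOH, rt
Reagents that add atoms: none
Why: Acid-catalysed transketalisation to methanol removes the acetonide without touching the ester or the stereocentre.

Step 17
Reactants: 27 methyl (R)-2,3-dihydroxypropanoate
Product: 28 methyl (R)-3-(TBS-oxy)-2-hydroxypropanoate
Conditions: TBSCl (1.05 equiv), imidazole, CH2Cl2, 0 °C
Reagents that add atoms: tert-butyldimethylsilyl chloride, CC(C)(C)[Si](C)(C)Cl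
Why: Selective silylation of the primary hydroxyl of the 1,2-diol leaves the secondary α-hydroxy ester free for etherification.

Step 18
Reactants: 25 syringyl-type phenol; 28 methyl (R)-3-(TBS-oxy)-2-hydroxypropanoate
Product: 30 methyl (S)-3-(TBS-oxy)-2-(4-{(2R,3R)-7-methoxy-3-(TBS-oxymethyl)-5-[3-(TBS-oxy)propyl]-2,3-dihydrobenzofuran-2-yl}-2,6-dimethoxyphenoxy)propanoate, via glycerate alkoxyphosphonium 29 (not isolated)
Conditions: 28 (1.5 equiv), PPh3, DIAD, THF, 0 °C→rt
Reagents that add atoms: none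
Why: Mitsunobu etherification at the carbon α to the ester, a good SN2 site, should proceed with clean inversion (R to S) and so installs C8'' in the configuration of the target.

Step 19
Reactants: 30 methyl (S)-2-aryloxy-3-silyloxypropanoate
Product: 32 (S)-3-(TBS-oxy)-2-(4-{(2R,3R)-7-methoxy-3-(TBS-oxymethyl)-5-[3-(TBS-oxy)propyl]-2,3-dihydrobenzofuran-2-yl}-2,6-dimethoxyphenoxy)propanal, via aluminium hemiacetal 31 (not isolated)
Conditions: DIBAL-H (1.1 equiv), CH2Cl2, −78 °C; MeOH, aq. Rochelle salt; crude aldehyde used at once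
Reagents that add atoms: none
Why: Partial reduction of the ester with DIBAL-H at −78 °C stops at the chelated tetrahedral aluminium hemiacetal 31, which releases the aldehyde only on work-up, so over-reduction and epimerisation at C8'' should be avoided.

Step 20
Reactants: 33 4-bromo-2-methoxyphenol
Product: 34 (4-bromo-2-methoxyphenoxy)(tert-butyl)dimethylsilane
Conditions: TBSCl, imidazole, DMF, rt
Reagents that add atoms: tert-butyldimethylsilyl chloride, CC(C)(C)[Si](C)(C)Cl
Why: Imidazole-promoted silylation protects the phenol as a silyl ether that tolerates bromine–lithium exchange and is removed with the other silyl groups at the end.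

Step 21
Reactants: 32 (S)-2-aryloxy-3-silyloxypropanal; 34 (4-bromo-2-methoxyphenoxy)(tert-butyl)dimethylsilane
Product: 36 (1R,2S)-3-(TBS-oxy)-1-[4-(TBS-oxy)-3-methoxyphenyl]-2-(4-{(2R,3R)-7-methoxy-3-(TBS-oxymethyl)-5-[3-(TBS-oxy)propyl]-2,3-dihydrobenzofuran-2-yl}-2,6-dimethoxyphenoxy)propan-1-ol, via aryllithium 35 (not isolated)
Conditions: 34 (2.5 equiv), n-BuLi (2.4 equiv), THF, −78 °C; then 32, THF, −78 °C; aq. NH4Cl
Reagents that add atoms: none
Why: Bromine–lithium exchange gives aryllithium 35, whose 1,2-addition to the α-aryloxy aldehyde should follow the polar Felkin–Anh model (C8''–OAr bond antiperiplanar to the incoming aryl group, approach past the C8'' hydrogen, no chelation by the weakly basic aryloxy oxygen or the bulky silyl ether) and set C7'' as R, the 1,2-anti (erythro) carbinol.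

Step 22
Reactants: 36 tetrasilyl erythro alcohol
Product: 37 (1R,2S)-1-(4-hydroxy-3-methoxyphenyl)-2-{4-[(2R,3R)-3-(hydroxymethyl)-5-(3-hydroxypropyl)-7-methoxy-2,3-dihydrobenzofuran-2-yl]-2,6-dimethoxyphenoxy}propane-1,3-diol (CNP0301567.1)
Conditions: TBAF (6 equiv), AcOH (6 equiv), THF, 0 °C→rt
Reagents that add atoms: none
Why: Fluoride-mediated cleavage of all four silyl ethers, buffered with acetic acid so that neither phenoxide nor acid chemistry can disturb the p-hydroxybenzylic carbinol or the cis ring, should deliver the target.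

## Compound list

1 | eugenol (4-allyl-2-methoxyphenol) | C=CCc1ccc(O)c(OC)c1 | starting material
2 | bis-boryl adduct: B-[3-(3-methoxy-4-(9-BBN-oxy)phenyl)propyl]-9-BBN | COc1cc(CCCB2C3CCCC2CCC3)ccc1OB1C2CCCC1CCC2 | intermediate
3 | 4-(3-hydroxypropyl)-2-methoxyphenol | COc1cc(CCCO)ccc1O | intermediate
4 | 3-[4-(allyloxy)-3-methoxyphenyl]propan-1-ol | C=CCOc1ccc(CCCO)cc1OC | intermediate
5 | Claisen dienone: 6-allyl-4-(3-hydroxypropyl)-2-methoxycyclohexa-2,4-dien-1-one (racemic) | C=CCC1C=C(CCCO)C=C(OC)C1=O | intermediate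
6 | 2-allyl-4-(3-hydroxypropyl)-6-methoxyphenol | C=CCc1cc(CCCO)cc(OC)c1O | intermediate
7 | 3-[3-allyl-4-(benzyloxy)-5-methoxyphenyl]propan-1-ol | C=CCc1cc(CCCO)cc(OC)c1OCc1ccccc1 | intermediate
8 | tert-butyl{3-[3-allyl-4-(benzyloxy)-5-methoxyphenyl]propoxy}dimethylsilane | C=CCc1cc(CCCO[Si](C)(C)C(C)(C)C)cc(OC)c1OCc1ccccc1 | intermediate
9 | vicinal diol: 3-{2-(benzyloxy)-3-methoxy-5-[3-(TBS-oxy)propyl]phenyl}propane-1,2-diol (racemic) | OCC(O)Cc1cc(CCCO[Si](C)(C)C(C)(C)C)cc(OC)c1OCc1ccccc1 | intermediate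
10 | 2-{2-(benzyloxy)-3-methoxy-5-[3-(TBS-oxy)propyl]phenyl}acetaldehyde | O=CCc1cc(CCCO[Si](C)(C)C(C)(C)C)cc(OC)c1OCc1ccccc1 | intermediate
11 | 2-{2-(benzyloxy)-3-methoxy-5-[3-(TBS-oxy)propyl]phenyl}acetic acid | OC(=O)Cc1cc(CCCO[Si](C)(C)C(C)(C)C)cc(OC)c1OCc1ccccc1 | intermediate
12 | (S)-4-benzyl-2-oxazolidinone | O=C1N[C@@H](Cc2ccccc2)CO1 | starting material
13 | mixed pivalic anhydride of 11 | CC(C)(C)C(=O)OC(=O)Cc1cc(CCCO[Si](C)(C)C(C)(C)C)cc(OC)c1OCc1ccccc1 | intermediate
14 | (S)-4-benzyl-3-(2-{2-(benzyloxy)-3-methoxy-5-[3-(TBS-oxy)propyl]phenyl}acetyl)oxazolidin-2-one | O=C(Cc1cc(CCCO[Si](C)(C)C(C)(C)C)cc(OC)c1OCc1ccccc1)N1[C@@H](Cc2ccccc2)COC1=O | intermediate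
15 | syringaldehyde (4-hydroxy-3,5-dimethoxybenzaldehyde) | COc1cc(C=O)cc(OC)c1O | starting material
16 | 4-formyl-2,6-dimethoxyphenyl methanesulfonate | COc1cc(C=O)cc(OC)c1OS(C)(=O)=O | intermediate
17 | (Z)-dibutylboron enolate of 14 | CCCCB(CCCC)O/C(=C\c1cc(CCCO[Si](C)(C)C(C)(C)C)cc(OC)c1OCc1ccccc1)N1[C@@H](Cc2ccccc2)COC1=O | intermediate
18 | dibutylboron aldolate of 19 | CS(=O)(=O)Oc1c(OC)cc([C@@H](OB(CCCC)CCCC)[C@H](c2cc(CCCO[Si](C)(C)C(C)(C)C)cc(OC)c2OCc2ccccc2)C(=O)N2[C@@H](Cc3ccccc3)COC2=O)cc1OC | intermediate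
19 | (4S)-4-benzyl-3-[(2S,3S)-2-aryl-3-hydroxy-3-(4-mesyloxy-3,5-dimethoxyphenyl)propanoyl]oxazolidin-2-one (aryl = 2-benzyloxy-3-methoxy-5-[3-(TBS-oxy)propyl]phenyl) | CS(=O)(=O)Oc1c(OC)cc([C@@H](O)[C@H](c2cc(CCCO[Si](C)(C)C(C)(C)C)cc(OC)c2OCc2ccccc2)C(=O)N2[C@@H](Cc3ccccc3)COC2=O)cc1OC | intermediate
20 | 4-[(1S,2R)-2-{2-(benzyloxy)-3-methoxy-5-[3-(TBS-oxy)propyl]phenyl}-1,3-dihydroxypropyl]-2,6-dimethoxyphenyl methanesulfonate | CS(=O)(=O)Oc1c(OC)cc([C@@H](O)[C@H](c2cc(CCCO[Si](C)(C)C(C)(C)C)cc(OC)c2OCc2ccccc2)CO)cc1OC | intermediate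
21 | 4-[(1S,2R)-2-{2-(benzyloxy)-3-methoxy-5-[3-(TBS-oxy)propyl]phenyl}-1-hydroxy-3-(TBS-oxy)propyl]-2,6-dimethoxyphenyl methanesulfonate | CS(=O)(=O)Oc1c(OC)cc([C@@H](O)[C@H](c2cc(CCCO[Si](C)(C)C(C)(C)C)cc(OC)c2OCc2ccccc2)CO[Si](C)(C)C(C)(C)C)cc1OC | intermediate
22 | 4-[(1S,2R)-1-hydroxy-2-{2-hydroxy-3-methoxy-5-[3-(TBS-oxy)propyl]phenyl}-3-(TBS-oxy)propyl]-2,6-dimethoxyphenyl methanesulfonate (key-step precursor) | CS(=O)(=O)Oc1c(OC)cc([C@@H](O)[C@H](c2cc(CCCO[Si](C)(C)C(C)(C)C)cc(OC)c2O)CO[Si](C)(C)C(C)(C)C)cc1OC | intermediate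
23 | alkoxyphosphonium phenoxide zwitterion of 22 | CS(=O)(=O)Oc1c(OC)cc([C@@H](O[P+](c2ccccc2)(c2ccccc2)c2ccccc2)[C@H](c2cc(CCCO[Si](C)(C)C(C)(C)C)cc(OC)c2[O-])CO[Si](C)(C)C(C)(C)C)cc1OC | intermediate
24 | 4-{(2R,3R)-7-methoxy-3-(TBS-oxymethyl)-5-[3-(TBS-oxy)propyl]-2,3-dihydrobenzofuran-2-yl}-2,6-dimethoxyphenyl methanesulfonate (cis; key-step product) | CS(=O)(=O)Oc1c(OC)cc([C@@H]2Oc3c(OC)cc(CCCO[Si](C)(C)C(C)(C)C)cc3[C@@H]2CO[Si](C)(C)C(C)(C)C)cc1OC | intermediate
25 | 4-{(2R,3R)-7-methoxy-3-(TBS-oxymethyl)-5-[3-(TBS-oxy)propyl]-2,3-dihydrobenzofuran-2-yl}-2,6-dimethoxyphenol | Oc1c(OC)cc([C@@H]2Oc3c(OC)cc(CCCO[Si](C)(C)C(C)(C)C)cc3[C@@H]2CO[Si](C)(C)C(C)(C)C)cc1OC | intermediate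
26 | methyl (R)-2,2-dimethyl-1,3-dioxolane-4-carboxylate | COC(=O)[C@H]1COC(C)(C)O1 | starting material
27 | methyl (R)-2,3-dihydroxypropanoate | COC(=O)[C@H](O)CO | intermediate
28 | methyl (R)-3-(TBS-oxy)-2-hydroxypropanoate | COC(=O)[C@H](O)CO[Si](C)(C)C(C)(C)C | intermediate
29 | alkoxyphosphonium cation of 28 | COC(=O)[C@H](O[P+](c1ccccc1)(c1ccccc1)c1ccccc1)CO[Si](C)(C)C(C)(C)C | intermediate
30 | methyl (S)-3-(TBS-oxy)-2-(4-{(2R,3R)-dihydrobenzofuran-2-yl}-2,6-dimethoxyphenoxy)propanoate (dihydrobenzofuran as in 25) | COC(=O)[C@H](CO[Si](C)(C)C(C)(C)C)Oc1c(OC)cc([C@@H]2Oc3c(OC)cc(CCCO[Si](C)(C)C(C)(C)C)cc3[C@@H]2CO[Si](C)(C)C(C)(C)C)cc1OC | intermediate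
31 | diisobutylaluminium hemiacetal of 30 | COC(O[Al](CC(C)C)CC(C)C)[C@H](CO[Si](C)(C)C(C)(C)C)Oc1c(OC)cc([C@@H]2Oc3c(OC)cc(CCCO[Si](C)(C)C(C)(C)C)cc3[C@@H]2CO[Si](C)(C)C(C)(C)C)cc1OC | intermediate
32 | (S)-3-(TBS-oxy)-2-(4-{(2R,3R)-dihydrobenzofuran-2-yl}-2,6-dimethoxyphenoxy)propanal (dihydrobenzofuran as in 25) | O=C[C@H](CO[Si](C)(C)C(C)(C)C)Oc1c(OC)cc([C@@H]2Oc3c(OC)cc(CCCO[Si](C)(C)C(C)(C)C)cc3[C@@H]2CO[Si](C)(C)C(C)(C)C)cc1OC | intermediate
33 | 4-bromo-2-methoxyphenol | COc1cc(Br)ccc1O | starting material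
34 | (4-bromo-2-methoxyphenoxy)(tert-butyl)dimethylsilane | COc1cc(Br)ccc1O[Si](C)(C)C(C)(C)C | intermediate
35 | 4-(TBS-oxy)-3-methoxyphenyllithium | [Li]c1ccc(O[Si](C)(C)C(C)(C)C)c(OC)c1 | intermediate
36 | (1R,2S)-3-(TBS-oxy)-1-[4-(TBS-oxy)-3-methoxyphenyl]-2-(4-{(2R,3R)-dihydrobenzofuran-2-yl}-2,6-dimethoxyphenoxy)propan-1-ol (dihydrobenzofuran as in 25) | COc1cc([C@@H](O)[C@H](CO[Si](C)(C)C(C)(C)C)Oc2c(OC)cc([C@@H]3Oc4c(OC)cc(CCCO[Si](C)(C)C(C)(C)C)cc4[C@@H]3CO[Si](C)(C)C(C)(C)C)cc2OC)ccc1O[Si](C)(C)C(C)(C)C | intermediate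
37 | (1R,2S)-1-(4-hydroxy-3-methoxyphenyl)-2-{4-[(2R,3R)-3-(hydroxymethyl)-5-(3-hydroxypropyl)-7-methoxy-2,3-dihydrobenzofuran-2-yl]-2,6-dimethoxyphenoxy}propane-1,3-diol | COc1cc([C@@H](O)[C@H](CO)Oc2c(OC)cc([C@@H]3Oc4c(OC)cc(CCCO)cc4[C@@H]3CO)cc2OC)ccc1O | target

## Step count and risks

Total step count: 22 (steps 9, 16, 17 and 20 are side-branch preparations).
Longest linear sequence: 18 steps (1–8, 10–15, 18, 19, 21, 22; eugenol to target).

Three steps most likely to fail:

1. Step 14 (ring closure). The activated benzylic C2–O bond may ionise before the phenoxide attacks, which would leak stereochemistry to the trans ring, or the oxyphosphonium may undergo anti-elimination to the stilbene. The fallback sets out from 21 and returns at 24. Oxidation of the carbinol of 21 with Dess–Martin periodinane would give the α-aryl ketone F1. Hydrogenolysis of its benzyl ether would give the phenol ketone F2, which under PPTS in warm toluene should cyclodehydrate to the 2-aryl-3-(silyloxymethyl)benzofuran F3. Enantioselective hydrogenation of the furan C2=C3 bond of F3 with a chiral ruthenium N-heterocyclic carbene catalyst (the class known to reduce 2-arylbenzofurans to 2-aryl-2,3-dihydrobenzofurans) adds both hydrogens to one face. The ring is then cis by construction, and the absolute sense would be matched by the choice of ligand antipode, giving 24.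

2. Step 21 (aryl addition). Chelated transition states may compete with the Felkin–Anh one, giving poor facial selectivity, or the basic aryllithium may epimerise the α-aryloxy aldehyde at C8''. The fallback sets out from ester 30 and returns at 36. Treatment of 30 with N,O-dimethylhydroxylamine hydrochloride and i-PrMgCl (THF, −20 °C) would give the Weinreb amide F4. Addition of aryllithium 35 at −78 °C would give the aryl ketone F5. Chelation-controlled reduction of F5 with Zn(BH4)2 in ether at low temperature (zinc bridging the ketone and C8'' aryloxy oxygens, hydride entering past the C8'' hydrogen) is the ketone counterpart that leads to the same 1,2-anti (erythro) alcohol 36.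

3. Step 18 (intermolecular etherification). The redox condensation of the di-ortho-substituted phenol may be slow, letting β-elimination of the activated glycerate compete and leaving the phenoxide of the cis ring exposed for a long time. The fallback sets out from 28 (with phenol 25) and returns at 30. The hydroxy ester 28 would be converted with Tf2O and 2,6-lutidine (CH2Cl2, −78 °C) into the glycerate triflate F6. This preformed electrophile would be displaced by the potassium phenoxide of 25 (K2CO3, MeCN, −20→0 °C) in a Williamson-type SN2 reaction with inversion, giving 30 without phosphine or azo reagent.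

## Further compounds

F1 | step 14 | 4-[(R)-2-{2-(benzyloxy)-3-methoxy-5-[3-(TBS-oxy)propyl]phenyl}-3-(TBS-oxy)propanoyl]-2,6-dimethoxyphenyl methanesulfonate (α-centre labile) | CS(=O)(=O)Oc1c(OC)cc(C(=O)[C@H](c2cc(CCCO[Si](C)(C)C(C)(C)C)cc(OC)c2OCc2ccccc2)CO[Si](C)(C)C(C)(C)C)cc1OC
F2 | step 14 | 4-[(R)-2-{2-hydroxy-3-methoxy-5-[3-(TBS-oxy)propyl]phenyl}-3-(TBS-oxy)propanoyl]-2,6-dimethoxyphenyl methanesulfonate (α-centre labile) | CS(=O)(=O)Oc1c(OC)cc(C(=O)[C@H](c2cc(CCCO[Si](C)(C)C(C)(C)C)cc(OC)c2O)CO[Si](C)(C)C(C)(C)C)cc1OC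
F3 | step 14 | 4-{7-methoxy-3-(TBS-oxymethyl)-5-[3-(TBS-oxy)propyl]benzofuran-2-yl}-2,6-dimethoxyphenyl methanesulfonate | CS(=O)(=O)Oc1c(OC)cc(-c2oc3c(OC)cc(CCCO[Si](C)(C)C(C)(C)C)cc3c2CO[Si](C)(C)C(C)(C)C)cc1OC
F4 | step 21 | (S)-N-methoxy-N-methyl-3-(TBS-oxy)-2-(4-{(2R,3R)-dihydrobenzofuran-2-yl}-2,6-dimethoxyphenoxy)propanamide (dihydrobenzofuran as in 25) | CON(C)C(=O)[C@H](CO[Si](C)(C)C(C)(C)C)Oc1c(OC)cc([C@@H]2Oc3c(OC)cc(CCCO[Si](C)(C)C(C)(C)C)cc3[C@@H]2CO[Si](C)(C)C(C)(C)C)cc1OC
F5 | step 21 | (S)-3-(TBS-oxy)-1-[4-(TBS-oxy)-3-methoxyphenyl]-2-(4-{(2R,3R)-dihydrobenzofuran-2-yl}-2,6-dimethoxyphenoxy)propan-1-one (dihydrobenzofuran as in 25) | COc1cc(C(=O)[C@H](CO[Si](C)(C)C(C)(C)C)Oc2c(OC)cc([C@@H]3Oc4c(OC)cc(CCCO[Si](C)(C)C(C)(C)C)cc4[C@@H]3CO[Si](C)(C)C(C)(C)C)cc2OC)ccc1O[Si](C)(C)C(C)(C)C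
F6 | step 18 | methyl (R)-3-(TBS-oxy)-2-(trifluoromethylsulfonyloxy)propanoate | COC(=O)[C@H](OS(=O)(=O)C(F)(F)F)CO[Si](C)(C)C(C)(C)C
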